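## Structural features

The target is a meso 2,5-diaryl-3,4-bis(hydroxymethyl)oxolane: one five-membered cyclic ether (ring A: O1, C2–C5) with two identical 4-hydroxy-3,5-dimethoxyphenyl groups (rings B and C) on C2 and C5 and a CH2OH group on each of C3 and C4. All four substituents lie on one face of ring A (2S,3S,4R,5R, mirror plane through O1 and the midpoint of C3–C4), so four contiguous stereocentres adjoin each other in the most crowded, least stable arrangement. Both ring C–O bonds are benzylic and para to a free phenol, so acid, hot base or a hydrogenolysis catalyst can open or epimerise them through quinone methide or benzylic cation chemistry. The free syringyl phenols are also easily oxidised. The real difficulty is therefore to install a contra-thermodynamic all-cis array under kinetic control and to expose it to nothing epimerising afterwards. The key step exploits the fact that O1–C5 and the bond from C4 to its exocyclic carbon sit on two neighbouring carbons. These two carbons can be the two carbons of an aryl alkyne, onto which the C2 hydroxyl and a carboxyl-level carbon are added together. The flat C4=C5 unit that results can then receive its two hydrogens last, from the face left open by the preset C2/C3 pair; because the target is meso, racemic intermediates suffice.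

## Logic of the disconnections

20 from 19. No skeletal bond is cut; four acyl C–O bonds (one methyl ester, three pivalates) are traced back, so both primary alcohols and both phenols stay masked until the last step. The sensitive p-hydroxybenzyl ether array is thereby kept out of every earlier step, and deprotection and adjustment of the oxidation level at the C4 carbon become one operation. The demand is that hydride delivery be faster than enolisation at the ester-bearing carbon, whose epimerisation would relieve the all-cis strain.

19 from 18. The C2–H and C3–H bonds (numbering of 18) are removed to give a flat, tetrasubstituted enol ether–acrylate. Two stereocentres are reduced to a question of face selectivity governed by the two that remain. The demand is syn addition of hydrogen from the face opposite the C4 and C5 substituents, without arene saturation or benzylic C–O hydrogenolysis.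

18 from 15 (key disconnection). The O1–C2 bond and the C3–CO2Me bond of 18 are cut together; what remains is an open-chain homopropargylic alcohol plus CO and methanol. Ring A and the carboxyl carbon are traded for one catalytic step, and the two stereocentres of 15 pass through unchanged. The demand is oxygen attack at the distal, aryl-bearing alkyne carbon with CO capture of the vinyl–metal bond. Because closure occurs with retention, the hydroxyl and acyloxymethyl groups of 15 must be syn along the extended butynol chain to end 4,5-cis.

15 from 12 and 14. The C(sp)–C(aryl) bond is cut. One arene is removed from the stereochemistry-setting phase, so the stereo pair is made on a small terminal alkyne. The demand is a cross-coupling mild enough for a free benzylic alcohol, three pivalates and a propargylic stereocentre.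

12 from 9 and 11. The C1–C2 bond between the carbinol carbon and the propargylic carbon is cut; this is the only step that must create relative configuration in an open chain. The pieces are an aromatic aldehyde and a four-carbon allenylmetal. The demand is syn selectivity, hence a Lewis-acid promoted open transition state with a stannane. A cyclic transition state with zinc or indium would give the anti isomer and, after closure, the 4,5-trans ring.

9 from 8, and 8 from 7. The C–Sn bond is cut with allylic transposition (SN2' displacement of a propargylic sulfonate), then the sulfonate S–O bond back to the alcohol. The demand is clean anti-SN2' delivery of tin without attack on the pivalate.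

7 from 5 and 6. The bond between the carbinol carbon and the alkyne is cut, leaving an α-acyloxy aldehyde and an ethynyl nucleophile. The demand is addition at low temperature to an enolisable, ester-bearing aldehyde.

5 from 3, and 3 from 1 and 2. The aldehyde carbonyl is traced to the C=C bond of a symmetrical alkene, whose cleavage gives two identical molecules; the two ester C–O bonds lead back to one molecule of 1 and two molecules of 2. The demands are complete double acylation and a reductive work-up that stops at the aldehyde.

11 from 10 and 2; 14 from 13 and 2. Only aryl ester C–O bonds are cut. The pivalate is chosen because it survives every later step and falls to the final hydride together with the other esters. The demand is complete acylation of hindered 2,6-disubstituted phenols.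

## Other disconnections considered

Alternative 1: The cut goes through both arenes. In each syringyl ring the bonds C2–C3 and C5–C6 (arene numbering from the carbon attached to ring A) are broken. The oxolane core then carries two three-carbon vinamidinium units, as in the all-cis bis(vinamidinium) salt A2, and the C3–C4–C5 unit of each arene comes from 1,3-dimethoxyacetone A3. Forward, A2 would condense twice with the enolate of A3 under KOtBu (addition, loss of the amine, ring closure, aromatisation) to give the all-cis bis(benzyl ether) A1; hydrogenolysis of the benzyl ethers would finish.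
- In its favour: all four stereocentres could be set in one operation on an arene-free, furan-derived core, where hydrogenation meets neither a benzylic C–O bond nor an electron-rich arene. The phenols appear unprotected. The mirror symmetry is used in both directions, which the chosen plan, with its racemic unsymmetrical intermediates, does not do.
- Against it here: A2 needs a Vilsmeier-type aminomethylenation of a diacetic acid whose ring oxygen is β to each carboxyl group. That step and the strongly basic annulation both pass through intermediates in which the C2–O and C5–O bonds are β, or vinylogously β, to an electron-poor π-system, so E1cB ring opening or epimerisation at C2/C5 threatens the all-cis array. The annulation with an α,α'-dialkoxy ketone must also succeed twice in one molecule. The final debenzylation of A1 puts two benzylic ring C–O bonds para to free phenols in front of a hydrogenolysis catalyst.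
- Comparison: on stereochemical economy the alternative is the better plan (one reduction sets everything, no acyclic diastereoselection). On mechanism the chosen route is safer, since after its stereocentres exist nothing more basic than cold hydride is used and no hydrogenolysis is needed. In step count the two should be similar, because the core of A2 needs its own multi-step preparation.

Alternative 2: The cut is at the two aryl–ring bonds, C2–Ar and C5–Ar, leaving the meso cis-oxolane-3,4-bis(quinolin-8-ylamide) A5 and two equivalents of 2-benzyloxy-5-iodo-1,3-dimethoxybenzene A6. Forward, each amide would direct Pd(OAc)2 (with AgOAc as iodide acceptor) to the neighbouring C–H bond next to the ring oxygen. The five-membered palladacycle can form only on the face of the amide, so each aryl group should arrive cis to its amide and give the all-cis diamide A4.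
- In its favour: A5 is one or two steps from a commercial cis-diacid derivative. Auxiliary-directed C–H arylation of cyclic carboxamides is a well-documented reaction type. The cis relationship is enforced by the mechanism and not by substrate bias. On stereocontrol in principle, and on step count up to the core, this is the better plan.
- Against it here: two bidentate amides on adjacent carbons can bind one palladium and stall the cycle. The second arylation must build the fully eclipsed all-cis array through a more strained palladacycle at high temperature, where epimerisation α to an amide is a realistic escape. The robust auxiliaries must be removed twice and taken to CH2OH without epimerisation. The benzyl ethers must then be cleaved by hydrogenolysis beside benzylic ring C–O bonds, and stoichiometric silver is consumed twice.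
- Comparison: shorter on paper, and more elegant in how the relative configuration is fixed. The chosen plan is more conservative: each of its bond-forming steps has close precedent on comparable substrates, and its end game needs neither auxiliary cleavage nor hydrogenolysis. After auxiliary removal and deprotection the alternative would probably be only a few steps shorter.

Alternative 3: The cut is the C3–C4 bond of ring A, replaced retrosynthetically by a sulfonyl bridge; the precursor is the cis-2,6-diaryl-1,4-oxathiane 4,4-dioxide diester A8. Forward, chlorination of one α-sulfonyl carbon (NCS, K2CO3) and treatment with DBU would let the other α-carbanion displace chloride to an episulfone. This extrudes SO2 and would give the meso 2,5-dihydrofuran diester A7 (Ramberg–Bäcklund reaction). Hydrogenation of C3=C4 from the face opposite both aryl groups, ester reduction and debenzylation would follow.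
- In its favour: A8 should be accessible two-directionally from two aldehyde units and a sulfur-bridged bis(acetate), with the 2,6-cis arrangement set under thermodynamic control in a chair (both aryl groups equatorial). The contraction does not touch C2/C5. The alkene of A7 is a plain maleate and not a push–pull enol ether, and both aryl groups shield the same face, so the final hydrogenation should be easier and at least as selective as in the chosen plan. On these points, and in its use of symmetry, the alternative is the equal or the better.
- Against it here: A8 is a β-alkoxy sulfone and ester on both sides and can open by E1cB elimination under the very bases the contraction needs. The displacement that forms the episulfone occurs at a fully substituted carbon. In A7 each C2/C5 hydrogen is benzylic, allylic, α to oxygen and γ to an ester, so DBU can move the double bond into conjugation with oxygen, epimerise C2/C5 or open the way to a furan. Hydrogenation must also spare, or be combined with, the benzyl ethers without cleaving the benzylic ring C–O bonds.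
- Comparison: probably two to four steps shorter. It sets the 2,5-cis relationship more simply but stakes the route on base-sensitive intermediates. The chosen plan keeps strong base away from every stereocentre-bearing intermediate and pays for this with one diastereoselective acyclic addition and more linear steps.

Key step: step 10

Remark on the chemistry: the target is meso, so all chiral intermediates are racemates (one enantiomer drawn). The isomer of 15 required is the one with OH and CH2OPiv on the same side of the extended C1–C4 butynol chain (1S*,2S*, syn; it reads as anti only if the chain is drawn through the CH2O carbon). Closure with retention turns syn into 4,5-cis, whereas the 1S*,2R* isomer would end as a 2,3-trans oxolane.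

## Steps

Step 1
Reactants: 1 cis-2-butene-1,4-diol; 2 pivaloyl chloride
Product: 3 (Z)-but-2-ene-1,4-diyl bis(2,2-dimethylpropanoate)
Conditions: PivCl (2.3 equiv), Et3N, DMAP (cat.), CH2Cl2, 0 → 20 °C
Reagents that add atoms: pivaloyl chloride (second equivalent), CC(C)(C)C(Cl)=O
Why: DMAP-catalysed O-acylation (nucleophilic acyl substitution) of both primary allylic hydroxyls, one molecule of the acid chloride being consumed per hydroxyl; the Z-alkene is untouched and no stereocentre is involved.

Step 2
Reactants: 3 (Z)-but-2-ene-1,4-diyl bis(2,2-dimethylpropanoate)
Product: 5 2-oxoethyl pivalate, via secondary ozonide 4 (not isolated)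
Conditions: O3, CH2Cl2, −78 °C; then Me2S, −78 → 20 °C
Reagents that add atoms: ozone, [O-][O+]=O
Why: Ozonolysis with reductive work-up: ozone adds to the electron-rich alkene, the adduct rearranges to the secondary ozonide 4 and Me2S reduces it, so the symmetrical C=C bond gives two molecules of 5; the hindered pivalates are inert to ozone.

Step 3
Reactants: 5 2-oxoethyl pivalate; 6 ethynylmagnesium bromide
Product: 7 2-hydroxybut-3-yn-1-yl pivalate (racemic)
Conditions: HC≡CMgBr (0.5 M in THF), THF, −78 °C; aq NH4Cl
Reagents that add atoms: none
Why: 1,2-Addition of an alkynyl Grignard reagent to the aldehyde; at −78 °C the aldehyde reacts far faster than the hindered pivalate, and the new stereocentre is formed as a racemate, which is all that is needed.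

Step 4
Reactants: 7 2-hydroxybut-3-yn-1-yl pivalate
Product: 8 2-(methanesulfonyloxy)but-3-yn-1-yl pivalate (racemic)
Conditions: MsCl, Et3N, CH2Cl2, −40 → 0 °C; used crude
Reagents that add atoms: methanesulfonyl chloride, CS(=O)(=O)Cl
Why: Sulfonylation (mesylation) of the secondary propargylic alcohol provides the leaving group for the SN2' step; the labile propargylic mesylate is carried on without chromatography.

Step 5
Reactants: 8 2-(methanesulfonyloxy)but-3-yn-1-yl pivalate
Product: 9 4-(tributylstannyl)buta-2,3-dien-1-yl pivalate (racemic allene)
Conditions: Bu3SnH, LiN(i-Pr)2, THF, 0 °C; CuBr·SMe2, −78 °C; then 8, −78 °C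
Reagents that add atoms: tributyltin hydride, CCCC[SnH](CCCC)CCCC
Why: Anti-SN2' displacement of the propargylic mesylate by the stannylcopper reagent gives the allenylstannane; mesylate is a far better leaving group than pivalate, so the ester is retained, and racemic 8 gives a racemic allene.

Step 6
Reactants: 10 syringaldehyde; 2 pivaloyl chloride
Product: 11 4-formyl-2,6-dimethoxyphenyl pivalate
Conditions: PivCl, Et3N, DMAP (cat.), CH2Cl2, 0 → 20 °C
Reagents that add atoms: none
Why: Acylation of the hindered but acidic phenol; the pivalate removes the acidic proton, protects the ring from oxidation and makes the aldehyde more electrophilic.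

Step 7
Reactants: 9 4-(tributylstannyl)buta-2,3-dien-1-yl pivalate; 11 4-formyl-2,6-dimethoxyphenyl pivalate
Product: 12 4-[(1S*,2S*)-1-hydroxy-2-(pivaloyloxymethyl)but-3-yn-1-yl]-2,6-dimethoxyphenyl pivalate (syn; racemic)
Conditions: BF3·OEt2, CH2Cl2, −78 °C; aq NaHCO3
Reagents that add atoms: none
Why: Lewis-acid promoted SE2' addition of an allenylstannane to an aldehyde: BF3 activates 11 and the γ-carbon of 9 attacks through an open antiperiplanar transition state in which the aryl group and the CH2OPiv substituent avoid each other, which should set both stereocentres syn (1S*,2S*) while loss of tin unveils the terminal alkyne. Any anti isomer is to be removed by chromatography at this stage.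

Step 8
Reactants: 13 4-bromo-2,6-dimethoxyphenol; 2 pivaloyl chloride
Product: 14 4-bromo-2,6-dimethoxyphenyl pivalate
Conditions: PivCl, Et3N, DMAP (cat.), CH2Cl2, 0 → 20 °C
Reagents that add atoms: none
Why: Phenol acylation as in step 6; the ester also lowers the electron density of the ring, which helps oxidative addition in step 9.

Step 9
Reactants: 12 4-[(1S*,2S*)-1-hydroxy-2-(pivaloyloxymethyl)but-3-yn-1-yl]-2,6-dimethoxyphenyl pivalate; 14 4-bromo-2,6-dimethoxyphenyl pivalate
Product: 15 (1S*,2S*)-1,4-bis(3,5-dimethoxy-4-pivaloyloxyphenyl)-2-(pivaloyloxymethyl)but-3-yn-1-ol (syn; racemic)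
Conditions: PdCl2(PhCN)2 (3 mol %), P(t-Bu)3·HBF4 (6 mol %), CuI (2 mol %), i-Pr2NH, 1,4-dioxane, 25 °C
Reagents that add atoms: none
Why: Sonogashira coupling: zerovalent palladium, formed in situ with the bulky electron-rich phosphine, inserts into the C–Br bond of 14, the copper acetylide of 12 transmetalates and reductive elimination forms the aryl–alkyne bond; room temperature and an amine base leave the free alcohol, the pivalates and both stereocentres untouched.

Step 10
Reactants: 15 (1S*,2S*)-1,4-bis(3,5-dimethoxy-4-pivaloyloxyphenyl)-2-(pivaloyloxymethyl)but-3-yn-1-ol
Product: 18 methyl (4S*,5S*)-2,5-bis(3,5-dimethoxy-4-pivaloyloxyphenyl)-4-(pivaloyloxymethyl)-4,5-dihydrofuran-3-carboxylate (4,5-cis; racemic), via vinylpalladium chloride 16 (not isolated), via acylpalladium chloride 17 (not isolated)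
Conditions: PdCl2(MeCN)2 (10 mol %), p-benzoquinone (1.5 equiv), CO (1 atm), MeOH/THF 4:1, 0 → 20 °C
Reagents that add atoms: carbon monoxide, [C-]#[O+]; methanol, CO
Why: Electrophilic divalent palladium binds the alkyne of 15 and the C1 hydroxyl adds anti to the metal at the aryl-bearing alkyne carbon, closing ring A in the 5-endo-dig mode (the only other mode, 4-exo-dig to an oxetane, is strained) and giving 16. CO inserts into the C–Pd bond to give 17, methanol cleaves this to the ester and zerovalent palladium, and p-benzoquinone with the two released protons restores divalent palladium. The closest known reaction type is the oxidative heterocyclisation–alkoxycarbonylation of alkynes carrying a pendant OH, established in the exo mode for 4-yn-1-ols and in the 5-endo mode for 2-alkynylphenols and 3-yne-1,2-diols. No stereocentre is created: C1 and C2 of 15 are untouched and become C5 and C4 of 18, so the syn pair translates with retention into the 4,5-cis pair. The selectivity needed is chemoselectivity: oxypalladation followed by CO capture must outrun protodepalladation of 16 and the alternative path through an alkoxycarbonylpalladium species that would end in an α-alkylidene lactone. The aryl-conjugated alkyne is polarised toward attack at its benzylic terminus, base-free methanol at 0 °C disfavours alkoxycarbonylpalladium formation, and the CO atmosphere makes insertion fast relative to protonolysis. The pivalates keep the phenols from oxidation by the quinone and are inert to the weakly acidic medium.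

Step 11
Reactants: 18 methyl (4S*,5S*)-2,5-bis(3,5-dimethoxy-4-pivaloyloxyphenyl)-4-(pivaloyloxymethyl)-4,5-dihydrofuran-3-carboxylate
Product: 19 methyl (2R*,3S*,4S*,5S*)-2,5-bis(3,5-dimethoxy-4-pivaloyloxyphenyl)-4-(pivaloyloxymethyl)oxolane-3-carboxylate (all-cis; racemic)
Conditions: H2 (40 bar), 5% Rh/Al2O3, EtOAc, 25 °C
Reagents that add atoms: none
Why: Heterogeneous hydrogenation delivers both hydrogens syn to the face of C2=C3 opposite the C4 CH2OPiv and C5 aryl groups, which should create the C2 and C3 stereocentres all-cis to the existing pair. Rh/Al2O3 is chosen because it reduces β-alkoxyacrylates under conditions that normally leave benzylic C–O bonds intact, and the acyloxy-deactivated arenes should resist saturation at room temperature.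

Step 12
Reactants: 19 methyl (2R*,3S*,4S*,5S*)-2,5-bis(3,5-dimethoxy-4-pivaloyloxyphenyl)-4-(pivaloyloxymethyl)oxolane-3-carboxylate
Product: 20 [(2S,3S,4R,5R)-2,5-bis(4-hydroxy-3,5-dimethoxyphenyl)oxolane-3,4-diyl]dimethanol (all-cis; meso)
Conditions: LiAlH4 (6 equiv), THF, −20 → 0 °C, inverse addition; aq KNaC4H4O6 then aq NH4Cl to pH 6, under N2
Reagents that add atoms: none
Why: Hydride reduction of esters: LiAlH4 converts the methyl ester and the alkyl pivalate into the two CH2OH groups and cleaves both aryl pivalates to the phenols in one operation. Adding 19 to excess cold hydride should make reduction faster than enolisation at C3, and the buffered, oxygen-free work-up avoids quinone methide formation and phenol oxidation, so no stereocentre changes and the racemate converges on the meso target.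

## Compound list

1 | cis-2-butene-1,4-diol | OC/C=C\CO | starting material
2 | pivaloyl chloride | CC(C)(C)C(Cl)=O | starting material
3 | (Z)-but-2-ene-1,4-diyl bis(2,2-dimethylpropanoate) | CC(C)(C)C(=O)OC/C=C\COC(=O)C(C)(C)C | intermediate
4 | 3,5-bis(pivaloyloxymethyl)-1,2,4-trioxolane (secondary ozonide, diastereomer mixture, not isolated) | CC(C)(C)C(=O)OCC1OOC(COC(=O)C(C)(C)C)O1 | intermediate
5 | 2-oxoethyl pivalate | CC(C)(C)C(=O)OCC=O | intermediate
6 | ethynylmagnesium bromide | C#C[Mg]Br | starting material
7 | 2-hydroxybut-3-yn-1-yl pivalate (racemic) | CC(C)(C)C(=O)OCC(O)C#C | intermediate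
8 | 2-(methanesulfonyloxy)but-3-yn-1-yl pivalate (racemic) | CC(C)(C)C(=O)OCC(OS(C)(=O)=O)C#C | intermediate
9 | 4-(tributylstannyl)buta-2,3-dien-1-yl pivalate (racemic allene) | CC(C)(C)C(=O)OCC=C=C[Sn](CCCC)(CCCC)CCCC | intermediate
10 | syringaldehyde (4-hydroxy-3,5-dimethoxybenzaldehyde) | COc1cc(C=O)cc(OC)c1O | starting material
11 | 4-formyl-2,6-dimethoxyphenyl pivalate | COc1cc(C=O)cc(OC)c1OC(=O)C(C)(C)C | intermediate
12 | 4-[(1S*,2S*)-1-hydroxy-2-(pivaloyloxymethyl)but-3-yn-1-yl]-2,6-dimethoxyphenyl pivalate (syn, racemic) | CC(C)(C)C(=O)Oc1c(OC)cc(cc1OC)[C@@H](O)[C@H](COC(=O)C(C)(C)C)C#C | intermediate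
13 | 4-bromo-2,6-dimethoxyphenol | COc1cc(Br)cc(OC)c1O | starting material
14 | 4-bromo-2,6-dimethoxyphenyl pivalate | COc1cc(Br)cc(OC)c1OC(=O)C(C)(C)C | intermediate
15 | (1S*,2S*)-1,4-bis(3,5-dimethoxy-4-pivaloyloxyphenyl)-2-(pivaloyloxymethyl)but-3-yn-1-ol (syn, racemic) | CC(C)(C)C(=O)Oc1c(OC)cc(cc1OC)[C@@H](O)[C@H](COC(=O)C(C)(C)C)C#Cc1cc(OC)c(OC(=O)C(C)(C)C)c(OC)c1 | intermediate
16 | [4,5-cis-2,5-bis(3,5-dimethoxy-4-pivaloyloxyphenyl)-4-(pivaloyloxymethyl)-4,5-dihydrofuran-3-yl]palladium chloride (further ligands omitted, not isolated) | CC(C)(C)C(=O)Oc1c(OC)cc(cc1OC)[C@H]1OC(=C([Pd]Cl)[C@H]1COC(=O)C(C)(C)C)c1cc(OC)c(OC(=O)C(C)(C)C)c(OC)c1 | intermediate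
17 | [4,5-cis-2,5-bis(3,5-dimethoxy-4-pivaloyloxyphenyl)-4-(pivaloyloxymethyl)-4,5-dihydrofuran-3-carbonyl]palladium chloride (further ligands omitted, not isolated) | CC(C)(C)C(=O)Oc1c(OC)cc(cc1OC)[C@H]1OC(=C(C(=O)[Pd]Cl)[C@H]1COC(=O)C(C)(C)C)c1cc(OC)c(OC(=O)C(C)(C)C)c(OC)c1 | intermediate
18 | methyl (4S*,5S*)-2,5-bis(3,5-dimethoxy-4-pivaloyloxyphenyl)-4-(pivaloyloxymethyl)-4,5-dihydrofuran-3-carboxylate (4,5-cis, racemic) | CC(C)(C)C(=O)Oc1c(OC)cc(cc1OC)[C@H]1OC(=C(C(=O)OC)[C@H]1COC(=O)C(C)(C)C)c1cc(OC)c(OC(=O)C(C)(C)C)c(OC)c1 | intermediate
19 | methyl (2R*,3S*,4S*,5S*)-2,5-bis(3,5-dimethoxy-4-pivaloyloxyphenyl)-4-(pivaloyloxymethyl)oxolane-3-carboxylate (all-cis, racemic) | CC(C)(C)C(=O)Oc1c(OC)cc(cc1OC)[C@H]1O[C@@H](c2cc(OC)c(OC(=O)C(C)(C)C)c(OC)c2)[C@@H](C(=O)OC)[C@H]1COC(=O)C(C)(C)C | intermediate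
20 | [(2S,3S,4R,5R)-2,5-bis(4-hydroxy-3,5-dimethoxyphenyl)oxolane-3,4-diyl]dimethanol (all-cis, meso; CNP0170897.3) | COc1cc([C@H]2O[C@@H](c3cc(OC)c(O)c(OC)c3)[C@@H](CO)[C@H]2CO)cc(OC)c1O | target

## Step count and least certain steps

Total step count: 12. Longest linear sequence: 10 steps (1 → 3 → 5 → 7 → 8 → 9 → 12 → 15 → 18 → 19 → 20; steps 1, 2, 3, 4, 5, 7, 9, 10, 11, 12).

Step 10 (key step). The most likely failure is loss of chemoselectivity around the vinyl–palladium stage. Protonolysis of the C–Pd bond before CO insertion would give a non-carbonylated enol ether that adds methanol. CO activation by the free alcohol could divert the substrate to an alkylidene lactone, and slow reoxidation could precipitate the metal. The 5-endo mode on an open-chain alkynol is less documented than the exo mode, which is why this step carries the main uncertainty. Fallback, with the same two bonds made in two known steps: from 15, electrophilic 5-endo-dig iodocyclisation (I2, NaHCO3, MeCN, 0 °C) should give 4,5-cis-3-iodo-2,5-bis(3,5-dimethoxy-4-pivaloyloxyphenyl)-4-(pivaloyloxymethyl)-4,5-dihydrofuran F1. Palladium-catalysed methoxycarbonylation of this vinyl iodide (PdCl2(PPh3)2, CO 1 atm, MeOH, Et3N, DMF, 60 °C) returns to the route at 18.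

Step 7. The open transition state may discriminate poorly between syn and anti for an aromatic aldehyde without α-branching, and BF3 may cause protodestannylation of 9; both would cut the supply of 12. Fallback (cyclic anti addition followed by inversion): from 8 and 11, Pd(PPh3)4/Et2Zn in THF at −20 °C generates the allenylzinc reagent. This adds through a cyclic transition state to give the anti alcohol 4-[(1R*,2S*)-1-hydroxy-2-(pivaloyloxymethyl)but-3-yn-1-yl]-2,6-dimethoxyphenyl pivalate F2. Mitsunobu inversion of the carbinol with chloroacetic acid (PPh3, DIAD, toluene, 0 °C) gives the syn chloroacetate 4-[(1S*,2S*)-1-(chloroacetoxy)-2-(pivaloyloxymethyl)but-3-yn-1-yl]-2,6-dimethoxyphenyl pivalate F3. Thiourea/NaHCO3 in ethanol at 50 °C removes the chloroacetyl group in the presence of the pivalates and rejoins the route at 12.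

Step 11. The tetrasubstituted push–pull alkene may hydrogenate slowly, and forcing conditions invite arene saturation on rhodium or hydrogenolysis of the benzylic ring C–O bonds. Fallback (reduction before hydrogenation, so the alkene is a plain enol ether and no ester-bearing stereocentre ever exists): from 18, LiAlH4 in THF at −20 → 0 °C should give [4,5-cis-2,5-bis(4-hydroxy-3,5-dimethoxyphenyl)-4,5-dihydrofuran-3,4-diyl]dimethanol F4. Hydrogenation of F4 under mild, neutral conditions (H2 1–5 bar, 5% Rh/Al2O3, EtOAc/EtOH with a trace of Et3N) from the face opposite the C4/C5 substituents comes back to the route at 20.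

Step 9. Oxidative addition into the aryl bromide may be slow compared with oxidative homocoupling of the alkyne, or the alkynol may cycloisomerise under the metal catalysts. Fallback (aryl–alkyne bond made before any stereocentre exists): from 7 and 14, Sonogashira coupling under the same catalyst system gives 4-[3-hydroxy-4-(pivaloyloxy)but-1-yn-1-yl]-2,6-dimethoxyphenyl pivalate F5. Mesylation (MsCl, Et3N) gives the mesylate 4-[3-(methanesulfonyloxy)-4-(pivaloyloxy)but-1-yn-1-yl]-2,6-dimethoxyphenyl pivalate F6. Stannylcopper SN2' displacement (Bu3SnH, LiN(i-Pr)2, CuBr·SMe2, THF, −78 °C) gives the aryl-substituted allenylstannane 4-[4-(pivaloyloxy)-1-(tributylstannyl)buta-1,2-dien-1-yl]-2,6-dimethoxyphenyl pivalate F7. BF3·OEt2-promoted syn addition of F7 to 11 rejoins the route at 15.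

## Further compounds

F1 | step 10 | 4,5-cis-3-iodo-2,5-bis(3,5-dimethoxy-4-pivaloyloxyphenyl)-4-(pivaloyloxymethyl)-4,5-dihydrofuran (racemic) | CC(C)(C)C(=O)Oc1c(OC)cc(cc1OC)[C@H]1OC(=C(I)[C@H]1COC(=O)C(C)(C)C)c1cc(OC)c(OC(=O)C(C)(C)C)c(OC)c1
F2 | step 7 | 4-[(1R*,2S*)-1-hydroxy-2-(pivaloyloxymethyl)but-3-yn-1-yl]-2,6-dimethoxyphenyl pivalate (anti, racemic) | CC(C)(C)C(=O)Oc1c(OC)cc(cc1OC)[C@H](O)[C@H](COC(=O)C(C)(C)C)C#C
F3 | step 7 | 4-[(1S*,2S*)-1-(chloroacetoxy)-2-(pivaloyloxymethyl)but-3-yn-1-yl]-2,6-dimethoxyphenyl pivalate (syn, racemic) | CC(C)(C)C(=O)Oc1c(OC)cc(cc1OC)[C@@H](OC(=O)CCl)[C@H](COC(=O)C(C)(C)C)C#C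
F4 | step 11 | [4,5-cis-2,5-bis(4-hydroxy-3,5-dimethoxyphenyl)-4,5-dihydrofuran-3,4-diyl]dimethanol (racemic) | COc1cc(cc(OC)c1O)[C@H]1OC(=C(CO)[C@H]1CO)c1cc(OC)c(O)c(OC)c1
F5 | step 9 | 4-[3-hydroxy-4-(pivaloyloxy)but-1-yn-1-yl]-2,6-dimethoxyphenyl pivalate (racemic) | CC(C)(C)C(=O)OCC(O)C#Cc1cc(OC)c(OC(=O)C(C)(C)C)c(OC)c1
F6 | step 9 | 4-[3-(methanesulfonyloxy)-4-(pivaloyloxy)but-1-yn-1-yl]-2,6-dimethoxyphenyl pivalate (racemic) | CC(C)(C)C(=O)OCC(OS(C)(=O)=O)C#Cc1cc(OC)c(OC(=O)C(C)(C)C)c(OC)c1
F7 | step 9 | 4-[4-(pivaloyloxy)-1-(tributylstannyl)buta-1,2-dien-1-yl]-2,6-dimethoxyphenyl pivalate (racemic allene) | CC(C)(C)C(=O)OCC=C=C([Sn](CCCC)(CCCC)CCCC)c1cc(OC)c(OC(=O)C(C)(C)C)c(OC)c1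
A1 | alternative 1 | all-cis 3,4-bis(benzyloxymethyl)-2,5-bis(4-hydroxy-3,5-dimethoxyphenyl)oxolane (meso) | COc1cc([C@H]2O[C@@H](c3cc(OC)c(O)c(OC)c3)[C@@H](COCc4ccccc4)[C@H]2COCc5ccccc5)cc(OC)c1O
A2 | alternative 1 | all-cis 3,4-bis(benzyloxymethyl)oxolane-2,5-diyl bis[1,3-bis(dimethylamino)trimethinium] bis(hexafluorophosphate) (meso) | CN(C)C=C(C=[N+](C)C)[C@H]1O[C@@H](C(C=[N+](C)C)=CN(C)C)[C@@H](COCc2ccccc2)[C@H]1COCc1ccccc1.F[P-](F)(F)(F)(F)F.F[P-](F)(F)(F)(F)F
A3 | alternative 1 | 1,3-dimethoxyacetone (1,3-dimethoxypropan-2-one) | COCC(=O)COC
A4 | alternative 2 | all-cis 2,5-bis(4-benzyloxy-3,5-dimethoxyphenyl)-N,N'-di(quinolin-8-yl)oxolane-3,4-dicarboxamide (meso) | COc1cc([C@H]2O[C@@H](c3cc(OC)c(OCc4ccccc4)c(OC)c3)[C@@H](C(=O)Nc5cccc6cccnc56)[C@H]2C(=O)Nc7cccc8cccnc78)cc(OC)c1OCc1ccccc1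
A5 | alternative 2 | cis-N,N'-di(quinolin-8-yl)oxolane-3,4-dicarboxamide (meso) | O=C(Nc1cccc2cccnc12)[C@H]1COC[C@H]1C(=O)Nc1cccc2cccnc12
A6 | alternative 2 | 2-benzyloxy-5-iodo-1,3-dimethoxybenzene | COc1cc(I)cc(OC)c1OCc1ccccc1
A7 | alternative 3 | dimethyl cis-2,5-bis(4-benzyloxy-3,5-dimethoxyphenyl)-2,5-dihydrofuran-3,4-dicarboxylate (meso) | COc1cc([C@H]2O[C@@H](c3cc(OC)c(OCc4ccccc4)c(OC)c3)C(C(=O)OC)=C2C(=O)OC)cc(OC)c1OCc1ccccc1
A8 | alternative 3 | dimethyl cis-2,6-bis(4-benzyloxy-3,5-dimethoxyphenyl)-1,4-oxathiane-3,5-dicarboxylate 4,4-dioxide (configuration at C3 and C5 not specified) | COC(=O)C1[C@H](c2cc(OC)c(OCc3ccccc3)c(OC)c2)O[C@H](c2cc(OC)c(OCc3ccccc3)c(OC)c2)C(C(=O)OC)S1(=O)=O
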